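I decided to answer your quick question with one time, not by integrating the flask.

    substrate ⇌ intermediate A (K1 = 8.0, k1 = 0.26 h⁻¹)
    coupling partner + intermediate A ⇌ intermediate B (K2 = 46 M⁻¹, k2 = 4.6 M⁻¹ h⁻¹)
    intermediate B ⇌ target (K3 = 0.34, k3 = 0.54 h⁻¹)
    target ⇌ isomer of the product (K4 = 0.14, k4 = 0.15 h⁻¹)
    gas ⇌ coupling partner, rate k5*(csat - [coupling partner]) (k5 = 0.63 h⁻¹, csat = 49 mM)

substrate 0.30 M (fed, over 30 min); gas 49 mM (held); time 8.0 d

- the state of affairs at 8.0 d: stopped, and by what, or still going (all of the substrate has reacted / it is still moving / forward and back rates have come level)
- share of the substrate used up at 8.0 d
- target at 8.0 d, in percent of the substrate charged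
- intermediate B at 8.0 d, in percent of the substrate charged
- intermediate A at 8.0 d, in percent of the substrate charged

- at the start none of coupling partner is dissolved
- the reaction counts as stopped when no species that holds the substrate changes by six tenths of a point or more over the second half of the time
- run time (flask): 8.0 d

**Your hunch.** You suspected the gas of holding this flask back: none of the coupling partner is dissolved at the start, and every step beyond intermediate A consumes or carries one. So I first asked where the flask rests, and then how long the gas needs to get it there.

**Resting shares.** With the partner at 49 mM, I gave each form a weight relative to intermediate A: 0.125 for substrate and 2.25 for intermediate B. Target and isomer follow by 0.34 and 0.14. The weights sum to 4.25, a partition sum, and using them assumes thermodynamic control. I committed to a conversion of 97.1%, with target 18.0%, intermediate B 52.9% and intermediate A 23.5%.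

**Fill time.** Forms holding a partner make up 73.5% of the charge, and the dissolved partner adds 16.3% of it. I replaced the falling deficit by its mean, 24.5 mM. The fill time, meaning this whole demand divided by the transfer rate at the mean deficit, came to 0.728 d. The run lasts about ten times as long, so I expected the resting shares to stand at 8.0 d.

**The forecast.** It said forward and back rates have come level, with conversion 97.1%, target 18%, intermediate B 53% and intermediate A 23.5%. Its ground was “the system should have settled at equilibrium with the dissolved partner back at saturation”. It put the gas uptake at roughly 10 h, and my fill time differs from that at 17.5 h.

**The flask.** The simulation gave forward and back rates have come level, with conversion 97.1%, target 18.0%, intermediate B 53.0% and intermediate A 23.5%.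

**Time compared.** Half of the gas transfer up to 8.0 d was done by 0.379 d, later than the 0.364 d that my fill time implies, and both are shorter than the run. By 1.60 d this flask had 99% of its transfer behind it, and at 4.00 d the partner already stood at 0.0490 M.

**Larger charge.** For the neighbour flask with 0.51 M of substrate, the same reckoning gives a fill time of 1.14 d, still shorter than 8.0 d, so I expected the same shares there. That neighbour flask computed to conversion 97.1%, target 18.0%, intermediate B 53.0% and intermediate A 23.5%.

All constants were set for the occasion; the run is a simulation.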